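# Total synthesis proposal for CNP0268544.8 (compound 24)

## Analysis of the target

- **Skeleton.** Compound 24 (C30H50N2O2) is a pentacyclic bis-quinolizidin-2-one. Unit 1 comprises N5, C1–C4 and C6–C10; unit 2 has the same atoms, primed. The units are joined head to tail by two (CH2)5 chains, C9→C1′ (chain a) and C9′→C1 (chain b). As a result C1, C10, C9, chain a, C1′, C10′, C9′ and chain b form a 16-membered ring made of carbon only.
- **Rings.** In each unit ring A (N5, C4, C3(CH3), C2(=O), C1, C10) is a 4-piperidone and ring B (N5, C6, C7, C8, C9, C10) is a piperidine. The C1–C10 bond belongs both to ring A and to the macrocycle.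
- **Configuration.** It is (1S,3S,9R,10R) in unit 1 and (1′R,3′S,9′S,10′R) in unit 2. C10/C10′ and C3/C3′ are homochiral, whereas C9/C9′ and C1/C1′ are heterochiral. H9/H10 are trans and H1/H10 cis in unit 1; H9′/H10′ are cis and H1′/H10′ trans in unit 2. The two constitutionally equal halves are therefore diastereomeric and the molecule has no symmetry.
- **Conformation.** On the trans-fused quinolizidines one of the two peri chains is axial and the other equatorial (C1 axial in unit 1, C9′ axial in unit 2). This avoids a syn-pentane contact between the chains. Both methyl groups are equatorial.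
- **Sensitive positions.** C1 and C3 are labile ketone α-centres. C10 can be lost by retro-Mannich or retro-aza-Michael cleavage. Any C10=N5 iminium ion can tautomerize to the C9=C10 enamine and erase C9.
- **What makes it hard.** A skeleton that carries only 9R and 9′S is meso. An end game under thermodynamic control can therefore give only racemate, so the pairing of each C9 with its C10 has to be set kinetically.
- **Feature the route exploits.** N5–C4 and C10–C1 of each ring A are the two σ-bonds of a formal [4+2] union. The partners are a C10=N5 imine and the 2-oxydiene C1=C2(O)–C3(CH3)=C4. The homochiral pair C10/C10′ calls for one enantiomer of a chiral ammonia equivalent used on both halves.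

## Retrosynthetic reasoning

**Rings B and B′ (24 ⇒ 23 ⇒ 22 ⇒ 21 ⇒ 20).** N5–C6 and N5′–C6′ are cut first. A 6-exo-tet N-alkylation creates no stereocentre. It also lets nitrogen stay non-basic (N-sulfinyl) and C10 free of iminium character until the last flask. The forward step has to close two piperidines and let C1, C3, C1′ and C3′ settle. Their favoured arrangement, once C9 and C10 are fixed, is the one found in 24. The C6 electrophiles come from the allyl arms of 20.

**Ring A′ and the macrocycle (20 ⇒ 17).** C1′–C10′ and N5′–C4′ are cut together. C1′–C10′ is the most congested bond of the carbocycle and carries the stereocentre that decides the diastereomer. Cutting there turns a tricycle into the open chain 17. Compound 17 has a sulfinimine head (C10′) and an isopropenyl ketone tail (C1′–C4′). The forward step has to close a 16-membered and a 6-membered ring and set C10′ independently of C9′.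

**Ring A (17 ⇒ 16 ⇒ 15 ⇒ 10 + 13).** The same pair of bonds, C1–C10 and N5–C4, is cut in unit 1, this time between two molecules. The head of the nucleophilic partner is kept at the alcohol level (13, then 15, 16, 17). At each stage only one imine and one diene can then meet, which enforces the heterochiral head-to-tail pairing.

**C9 and C9′ (10 ⇐ 8, 13 ⇐ 12 ⇐ 11; 8 and 11 ⇒ 6 + 7).** C9–C8 and C9′–C8′ are cut. Both enantiomeric α-allyl aldehydes come from one achiral keto aldehyde 6 and allylsilane 7, using the two enantiomers of one organocatalyst. The same sulfinamide 9 serves both halves.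

**The C9 backbone (6 ⇒ 5 ⇒ 3 ⇒ 1, 2, 4).** C1–C9 of oleic acid 1 deliver C2, C1, the five chain carbons, C9 and C10. Grignard reagent 4 delivers C3, its methyl group and C4.

## Alternatives that were turned down

**Alternative 1: the textbook route.**
- Disconnection: cut inside chain b.
- Forward key step: ring-closing metathesis of the seco-diene A1 (second-generation Grubbs catalyst), then hydrogenation to 24.
- Reasons for rejection:
  - A1 already contains all four heterocycles and all eight stereocentres, so the key step builds none of what is hard.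
  - Two different quinolizidinones would have to be made separately.
  - Their C1–alkyl bonds would need alkylation of β-amino ketone enolates with unactivated halides.
  - Two basic amines burden the metathesis.
  - The step count would be roughly double that of the present route.

**Alternative 2: the biomimetic cut.**
- Disconnection: C1–C10 and C1′–C10′ are cut inside the 24-membered bis-lactam diketone A2.
- Forward key step: double reductive activation (IrCl(CO)(PPh3)2, (Me2HSi)2O, then acid) and two transannular Mannich closures to 24.
- Reasons for rejection: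
  - C3 is labile, so A2 is in effect meso.
  - Each iminium ion is attacked under control of its own C9 with the same relative topicity. That favours the centrosymmetric diastereomer and not 24.
  - Iminium–enamine tautomerization erases C9.
  - Whatever 24 forms is racemic.

**Alternative 3: carbocycle by cyclodimerization.**
- Disconnection: double Dieckmann condensation of dimethyl nonanedioate A3 to the bis(β-keto ester) A4. This is followed by γ-alkylation at C9/C9′ and amination of the C10/C10′ ketones.
- What is attractive: A4 maps C10, C1 and C2 exactly, and no late macrocyclization is needed.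
- Reasons for rejection:
  - The head-to-head isomer forms as easily as A4.
  - All α-centres are labile.
  - The C10 ketone is flanked by two similar branches, so neither imine geometry nor facial selectivity can be controlled.
  - Nothing can make C9/C9′ heterochiral while C10/C10′ stay homochiral.

Key step: step 12

Remark: C1, C3, C1′ and C3′ are labile ketone α-centres in 14–23. They are drawn with the configuration of 24, which is fixed only by the equilibration in step 15.

## Route

Step 1
Reactants: 1 oleic acid; 2 N,O-dimethylhydroxylamine hydrochloride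
Product: 3 (9Z)-N-methoxy-N-methyloctadec-9-enamide
Conditions: 1,1′-carbonyldiimidazole, CH2Cl2, 23 °C
Reagents that add atoms: none
Why: Acyl imidazolide formation and aminolysis (Weinreb amide synthesis); the isolated Z alkene is inert.

Step 2
Reactants: 3 Weinreb amide; 4 isopropenylmagnesium bromide
Product: 5 (11Z)-2-methylicosa-1,11-dien-3-one
Conditions: THF, 0 °C; 1 M HCl
Reagents that add atoms: none
Why: Weinreb ketone synthesis; the magnesium chelate of the tetrahedral adduct lasts until the quench, so neither over-addition nor conjugate addition to the new enone can occur.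

Step 3
Reactants: 5 dienone
Product: 6 10-methyl-9-oxoundec-10-enal
Conditions: O3 (1 equiv, Sudan Red 7B end point), CH2Cl2, −78 °C; Me2S
Reagents that add atoms: ozone [O-][O+]=O
Why: Ozonolysis; electrophilic ozone should take the electron-rich cis-dialkyl alkene well before the acceptor-substituted 1,1-disubstituted alkene, and the indicator stops the gas flow at that point.

Step 4
Reactants: 6 keto aldehyde; 7 allyltrimethylsilane
Product: 8 (2R)-10-methyl-9-oxo-2-(prop-2-en-1-yl)undec-10-enal
Conditions: (2S,5S)-5-benzyl-2-tert-butyl-3-methylimidazolidin-4-one·CF3CO2H (20 mol %), (NH4)2Ce(NO3)6 (2 equiv), NaHCO3, H2O, DME, −20 °C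
Reagents that add atoms: none
Why: Enantioselective α-allylation by singly-occupied-orbital (SOMO) enamine catalysis; tetravalent cerium oxidizes the E enamine to a radical cation whose Re face is shielded by the benzyl group, so the allylsilane adds to the Si face and sets C9 as R. The electrophilic radical cation should ignore the electron-poor enone.

Step 5
Reactants: 8 (R)-aldehyde; 9 (S)-2-methylpropane-2-sulfinamide
Product: 10 (S)-N-[(1E,2R)-10-methyl-9-oxo-2-(prop-2-en-1-yl)undec-10-en-1-ylidene]-2-methylpropane-2-sulfinamide
Conditions: CuSO4 (anhydrous), CH2Cl2, 23 °C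
Reagents that add atoms: none
Why: Sulfinimine condensation under neutral dehydration; the aldehyde reacts and the ketone does not, and C9 should not epimerize.

Step 6
Reactants: 6 keto aldehyde; 7 allyltrimethylsilane
Product: 11 (2S)-10-methyl-9-oxo-2-(prop-2-en-1-yl)undec-10-enal
Conditions: (2R,5R)-5-benzyl-2-tert-butyl-3-methylimidazolidin-4-one·CF3CO2H (20 mol %), (NH4)2Ce(NO3)6 (2 equiv), NaHCO3, H2O, DME, −20 °C
Reagents that add atoms: none
Why: Same SOMO α-allylation with the mirror-image catalyst; addition to the Re face of the enamine sets C9′ as S.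

Step 7
Reactants: 11 (S)-aldehyde
Product: 12 (10S)-10-(hydroxymethyl)-2-methyltrideca-1,12-dien-3-one
Conditions: NaBH4, CH2Cl2/EtOH, −78 °C
Reagents that add atoms: none
Why: Chemoselective borohydride reduction; at −78 °C the aldehyde is reduced much faster than the conjugated ketone. This parks C10′ at the alcohol level so that the nucleophilic partner carries no electrophilic head.

Step 8
Reactants: 12 keto alcohol
Product: 13 (3Z,10S)-2-methyl-3-(trimethylsilyloxy)-10-[(trimethylsilyloxy)methyl]trideca-1,3,12-triene
Conditions: Me3SiOSO2CF3 (2.2 equiv), Et3N, Et2O, 0 °C; pentane extraction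
Reagents that add atoms: trimethylsilyl trifluoromethanesulfonate C[Si](C)(C)OS(=O)(=O)C(F)(F)F
Why: Soft enolization to a 2-silyloxydiene; the ketone can enolize only towards C1 because its other neighbour is the sp2 carbon C3, and the Z enol ether is the usual outcome. The alcohol is silylated in the same operation.

Step 9
Reactants: 10 (9R)-sulfinimine; 13 silyloxydiene
Product: 15 ring A alcohol of unit 1, via open-chain Mannich adduct 14 (not isolated)
Conditions: Me3SiOSO2CF3 (1.1 equiv), CH2Cl2, −78 to −20 °C; aq. NaHCO3; citric acid, MeOH, 0 °C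
Reagents that add atoms: none
Why: Mukaiyama–Mannich addition followed by 6-endo-trig aza-Michael closure (stepwise aza-Diels–Alder reaction) forms C1–C10 and N5–C4. In the s-cis (S)-sulfinimine the tert-butyl group blocks one face and the non-chelating silyl nucleophile enters on the Si face of C10 (open transition state), which gives 10R. Without amine base the enone tail of 10 cannot enolize, and the more Lewis basic sulfinimine should bind the silyl cation first.

Step 10
Reactants: 15 ring A alcohol
Product: 16 ring A aldehyde
Conditions: Dess–Martin periodinane, NaHCO3, CH2Cl2, 0 °C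
Reagents that add atoms: none
Why: Dess–Martin oxidation under buffered conditions should spare the sulfinamide, the enone and the alkenes, and should leave C9′ untouched.

Step 11
Reactants: 16 ring A aldehyde; 9 (S)-2-methylpropane-2-sulfinamide
Product: 17 seco sulfinimine
Conditions: CuSO4 (anhydrous), CH2Cl2, 23 °C
Reagents that add atoms: none
Why: Same neutral sulfinimine condensation as in step 5; only the aldehyde condenses.

Step 12
Reactants: 17 seco sulfinimine
Product: 20 macrocyclic bis(N-sulfinylpiperidinone), via silyl dienol ether 18 (not isolated), via macrocyclic Mannich adduct 19 (not isolated)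
Conditions: LiN(SiMe3)2 (1.1 equiv), Me3SiCl (present from the start), THF, −78 °C; evaporation, pentane filtration; syringe-pump addition to Me3SiOSO2CF3 (1.2 equiv), CH2Cl2 (final 1 mM), −78 to −20 °C; aq. NaHCO3
Reagents that add atoms: none
Why: Proposed new method: the bond-forming events are those of step 9 (Mukaiyama–Mannich addition of a 2-silyloxydiene to a silyl-activated N-tert-butanesulfinyl aldimine, then aza-Michael closure), but their use to close a large ring is not known; the closest known reaction types are the intermolecular version and Mukaiyama aldol or metal-enolate macroaldolizations to rings of 14 to 16 members. Kinetic deprotonation under in situ silylation converts the isopropenyl ketone, whose only enolizable position is C1′, into the Z dienol ether 18, and no base is present when the Lewis acid arrives, which protects the C9′–H next to the imine. The silyl triflate activates the sulfinimine, C1′ attacks C10′ (16-exo-trig, closes the carbocycle) to give 19, and the sulfinamide nitrogen then adds to C4′ of the activated enone (6-endo-trig, closes ring A′). C10′ is controlled by sulfur alone: the tert-butyl group of the s-cis sulfinimine blocks one face and the nucleophile enters on the Si face through an open transition state, which gives 10′R. C9′ carries two primary alkyl branches of nearly equal size and exerts no Felkin-type bias, so the auxiliary that gave the 9,10-trans pair in step 9 should give the 9′,10′-cis pair here. C1′ and C3′ arise as labile α-centres and are settled in step 15. Ring closure must beat oligomerization, which slow addition to about 1 mM should secure because 18 has one nucleophilic and one electrophilic terminus and no smaller ring is open to them. C1′ must be the only nucleophile, which holds because the ring A ketone is flanked by two tertiary carbons and could only form a quaternary centre.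

Step 13
Reactants: 20 macrocyclic bis(N-sulfinylpiperidinone)
Product: 21 macrocyclic diol
Conditions: dicyclohexylborane (2.4 equiv), THF, 0 °C; NaBO3·4H2O, THF/H2O, 23 °C
Reagents that add atoms: sodium perborate [Na+].[O-]OB=O
Why: Anti-Markovnikov hydroboration–oxidation; the two terminal alkenes react within minutes at 0 °C, whereas both ketones are flanked by two tertiary carbons. Perborate is a mild oxidant that should spare the sulfinamides.

Step 14
Reactants: 21 macrocyclic diol
Product: 22 macrocyclic dimesylate
Conditions: CH3SO2Cl, Et3N, CH2Cl2, −10 °C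
Reagents that add atoms: methanesulfonyl chloride CS(=O)(=O)Cl
Why: Standard mesylation of two primary alcohols; nitrogen is blocked by the sulfinyl groups.

Step 15
Reactants: 22 macrocyclic dimesylate
Product: 24 target bis-quinolizidinone, via bis(piperidinone) dihydrochloride 23 (not isolated)
Conditions: HCl (4 M in dioxane), MeOH, 0 °C; evaporation; K2CO3, MeCN (5 mM), 45 °C; K2CO3, MeOH, 23 °C
Reagents that add atoms: none
Why: Acidic methanolysis of both sulfinamides, then two 6-exo-tet N-alkylations (SN2) close rings B and B′ without touching C9 or C10. Mild base then equilibrates the α-centres through the enolates: each methyl group goes equatorial, and at each peri pair C1/C9 one chain stays axial and one equatorial to avoid the syn-pentane contact. This corresponds to 1S,3S for the 9R,10R unit and 1′R,3′S for the 9′S,10′R unit.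

## Compound list

1 | oleic acid, (9Z)-octadec-9-enoic acid | CCCCCCCC/C=C\CCCCCCCC(=O)O | starting material
2 | N,O-dimethylhydroxylamine hydrochloride | CNOC.Cl | starting material
3 | (9Z)-N-methoxy-N-methyloctadec-9-enamide | CCCCCCCC/C=C\CCCCCCCC(=O)N(C)OC | intermediate
4 | isopropenylmagnesium bromide | CC(=C)[Mg]Br | starting material
5 | (11Z)-2-methylicosa-1,11-dien-3-one | CCCCCCCC/C=C\CCCCCCCC(=O)C(C)=C | intermediate
6 | 10-methyl-9-oxoundec-10-enal | O=CCCCCCCCC(=O)C(C)=C | intermediate
7 | allyltrimethylsilane | C=CC[Si](C)(C)C | starting material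
8 | (2R)-10-methyl-9-oxo-2-(prop-2-en-1-yl)undec-10-enal | C=CC[C@H](C=O)CCCCCCC(=O)C(C)=C | intermediate
9 | (S)-2-methylpropane-2-sulfinamide | CC(C)(C)[S@](=O)N | starting material
10 | (S)-N-[(1E,2R)-10-methyl-9-oxo-2-(prop-2-en-1-yl)undec-10-en-1-ylidene]-2-methylpropane-2-sulfinamide | C=CC[C@H](/C=N/[S@@](=O)C(C)(C)C)CCCCCCC(=O)C(C)=C | intermediate
11 | (2S)-10-methyl-9-oxo-2-(prop-2-en-1-yl)undec-10-enal | C=CC[C@@H](C=O)CCCCCCC(=O)C(C)=C | intermediate
12 | (10S)-10-(hydroxymethyl)-2-methyltrideca-1,12-dien-3-one | C=CC[C@@H](CO)CCCCCCC(=O)C(C)=C | intermediate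
13 | (3Z,10S)-2-methyl-3-(trimethylsilyloxy)-10-[(trimethylsilyloxy)methyl]trideca-1,3,12-triene | C=CC[C@@H](CO[Si](C)(C)C)CCCCC/C=C(\O[Si](C)(C)C)C(C)=C | intermediate
14 | open-chain Mannich adduct (1S,9R,10R,9′S): C10 bears NH-(S)-S(O)tBu, C1 bears C(=O)C(CH3)=CH2 and chain b ending in CH(allyl)CH2OSiMe3 | C=C(C)C(=O)CCCCCC[C@H](CC=C)[C@@H](N[S@@](=O)C(C)(C)C)[C@H](CCCCC[C@H](CO[Si](C)(C)C)CC=C)C(=O)C(C)=C | intermediate
15 | ring A alcohol (1S,3S,9R,10R,9′S): N5-[(S)-tert-butylsulfinyl]piperidin-4-one, C10 bears CH(allyl)(CH2)6C(=O)C(CH3)=CH2, C1 bears (CH2)5CH(allyl)CH2OH | C=C(C)C(=O)CCCCCC[C@H](CC=C)[C@H]1N([S@@](=O)C(C)(C)C)C[C@H](C)C(=O)[C@H]1CCCCC[C@H](CO)CC=C | intermediate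
16 | ring A aldehyde (C10′ as CHO) | C=C(C)C(=O)CCCCCC[C@H](CC=C)[C@H]1N([S@@](=O)C(C)(C)C)C[C@H](C)C(=O)[C@H]1CCCCC[C@H](C=O)CC=C | intermediate
17 | seco sulfinimine (C10′ as (E)-CH=N-(S)-S(O)tBu) | C=C(C)C(=O)CCCCCC[C@H](CC=C)[C@H]1N([S@@](=O)C(C)(C)C)C[C@H](C)C(=O)[C@H]1CCCCC[C@H](/C=N/[S@@](=O)C(C)(C)C)CC=C | intermediate
18 | (Z)-trimethylsilyl dienol ether of 17 at C1′=C2′ | C=C(C)/C(O[Si](C)(C)C)=C/CCCCC[C@H](CC=C)[C@H]1N([S@@](=O)C(C)(C)C)C[C@H](C)C(=O)[C@H]1CCCCC[C@H](/C=N/[S@@](=O)C(C)(C)C)CC=C | intermediate
19 | macrocyclic Mannich adduct: 16-membered ring closed, ring A′ still open | O=C1[C@@H](C)CN([S@@](=O)C(C)(C)C)[C@@H]2[C@@H](CC=C)CCCCC[C@@H](C(=O)C(C)=C)[C@H](N[S@@](=O)C(C)(C)C)[C@H](CC=C)CCCCC[C@H]12 | intermediate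
20 | macrocyclic bis(N-sulfinylpiperidin-4-one) (1S,3S,9R,10R,1′R,3′S,9′S,10′R), allyl on C9 and C9′ | O=C1[C@@H](C)CN([S@@](=O)C(C)(C)C)[C@@H]2[C@@H](CC=C)CCCCC[C@H]3C(=O)[C@@H](C)CN([S@@](=O)C(C)(C)C)[C@@H]3[C@H](CC=C)CCCCC[C@H]12 | intermediate
21 | macrocyclic diol (3-hydroxypropyl on C9 and C9′) | O=C1[C@@H](C)CN([S@@](=O)C(C)(C)C)[C@@H]2[C@@H](CCCO)CCCCC[C@H]3C(=O)[C@@H](C)CN([S@@](=O)C(C)(C)C)[C@@H]3[C@H](CCCO)CCCCC[C@H]12 | intermediate
22 | macrocyclic dimesylate | O=C1[C@@H](C)CN([S@@](=O)C(C)(C)C)[C@@H]2[C@@H](CCCOS(C)(=O)=O)CCCCC[C@H]3C(=O)[C@@H](C)CN([S@@](=O)C(C)(C)C)[C@@H]3[C@H](CCCOS(C)(=O)=O)CCCCC[C@H]12 | intermediate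
23 | bis(NH-piperidin-4-one) dimesylate dihydrochloride | O=C1[C@@H](C)CN[C@@H]2[C@@H](CCCOS(C)(=O)=O)CCCCC[C@H]3C(=O)[C@@H](C)CN[C@@H]3[C@H](CCCOS(C)(=O)=O)CCCCC[C@H]12.Cl.Cl | intermediate
24 | CNP0268544.8, (1S,3S,9R,10R,1′R,3′S,9′S,10′R)-bis-quinolizidin-2-one macrocycle | C[C@H]1CN2CCC[C@H]3CCCCC[C@H]4C(=O)[C@@H](C)CN5CCC[C@H](CCCCC[C@H](C1=O)[C@@H]32)[C@H]45 | target

## Step count and least certain steps

Total step count: 15. Longest linear sequence: 13 (steps 1–3 and 6–15).

**Step 12 (key step).**
- Intermolecular addition may outrun ring closure, because the effective molarity of a flexible 16-membered closure is low and attack at the branched C10′ is slow.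
- The activated sulfinimine may tautomerize to the ene-sulfinamide, with loss of C9′.
- The aza-Michael closure may stop half way.
- Fallback (from 16, rejoining at 23): it replaces the silyl nucleophile and open transition state by a preformed metal enolate and a closed chelate.
  - Both elements are known. Kinetic lithium enolates of ketones add to N-tert-butanesulfinyl aldimines, and kinetic metal enolates have closed 16-membered rings in macroaldolizations.
  - Aldehyde 16 is condensed with commercial (R)-2-methylpropane-2-sulfinamide (CuSO4) to the (R)-configured seco sulfinimine F1, because the closed transition state inverts the sense of induction.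
  - F1 is added slowly to LiN(SiMe3)2 (1.05 equiv) in THF at −78 °C (1 mM). On warming, the lithium sulfinamide closes ring A′ to the mixed-sulfur macrocycle F2.
  - The conditions of steps 13 and 14 give the diol F3 and the dimesylate F4. Acidic methanolysis of F4 gives 23.

**Step 9.**
- Silyloxydiene 13 may add in Mukaiyama–Michael fashion to the free enone tail of 10.
- Facial selectivity may erode if part of the reaction runs through a chelated transition state.
- Fallback (from 10, rejoining at 15): no electrophilic alkene is left in the flask.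
  - Compound 10 is converted (LiN(SiMe3)2, Me3SiCl present from the start, −78 °C) into the imine dienol ether F5.
  - F5 is added slowly to an excess of 13 and Me3SiOSO2CF3. Selectivity now rests on stoichiometry.
  - Work-up hydrolyses the unused tail back to the enone of 15, and the surplus 13 returns as 12.

**Step 4 (and step 6).**
- Enantioselectivity may be insufficient.
- The strong oxidant may damage the keto aldehyde.
- Fallback (from 6, rejoining at 10 and 11): it uses the fact that both enantiomers are needed in equal amounts.
  - Racemic α-allylation (pyrrolidine, Pd(PPh3)4, allyl acetate, DMSO) gives the racemic allyl aldehyde F6.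
  - Condensation with 9 gives 10 together with the (9S)-sulfinimine F7. The two diastereomers are separated by chromatography.
  - F7 is hydrolysed with dilute aqueous acid to 11.

**Step 13.**
- The ketones may be partly reduced.
- Sulfur may be oxidized during the oxidative work-up.
- Fallback (from 20, rejoining at 24): boron is avoided.
  - An aldehyde-selective Wacker-type oxidation (PdCl2(PhCN)2, CuCl2·2H2O, AgNO2, t-BuOH/MeNO2, O2) gives the dialdehyde F8.
  - Treatment with HCl/MeOH and then NaBH(OAc)3 closes both rings B by reductive amination to give 24.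

**Step 15.**
- C10 may be lost by retro-aza-Michael opening of the free secondary β-amino ketones while they are warmed with base.
- Intermolecular N-alkylation may compete.
- The α-centre equilibrium may be shifted by macrocyclic strain.
- Fallback (from 21, rejoining at 24): ring closure takes place at low temperature.
  - Treatment of 21 with HCl/MeOH gives the bis(amino alcohol) F9.
  - F9 is cyclodehydrated under Appel conditions (PPh3, CBr4, Et3N, CH2Cl2, 0 °C). The brief base equilibration follows.

## Further compounds

F1 | step 12 | seco sulfinimine made with (R)-sulfinamide at C10′ | C=C(C)C(=O)CCCCCC[C@H](CC=C)[C@H]1N([S@@](=O)C(C)(C)C)C[C@H](C)C(=O)[C@H]1CCCCC[C@H](/C=N/[S@](=O)C(C)(C)C)CC=C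
F2 | step 12 | macrocyclic bis(N-sulfinylpiperidinone), (S)-sulfinyl on N5 and (R)-sulfinyl on N5′ | O=C1[C@@H](C)CN([S@@](=O)C(C)(C)C)[C@@H]2[C@@H](CC=C)CCCCC[C@H]3C(=O)[C@@H](C)CN([S@](=O)C(C)(C)C)[C@@H]3[C@H](CC=C)CCCCC[C@H]12
F3 | step 12 | diol from F2 | O=C1[C@@H](C)CN([S@@](=O)C(C)(C)C)[C@@H]2[C@@H](CCCO)CCCCC[C@H]3C(=O)[C@@H](C)CN([S@](=O)C(C)(C)C)[C@@H]3[C@H](CCCO)CCCCC[C@H]12
F4 | step 12 | dimesylate from F3 | O=C1[C@@H](C)CN([S@@](=O)C(C)(C)C)[C@@H]2[C@@H](CCCOS(C)(=O)=O)CCCCC[C@H]3C(=O)[C@@H](C)CN([S@](=O)C(C)(C)C)[C@@H]3[C@H](CCCOS(C)(=O)=O)CCCCC[C@H]12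
F5 | step 9 | (Z)-trimethylsilyl dienol ether of sulfinimine 10 | C=CC[C@H](/C=N/[S@@](=O)C(C)(C)C)CCCCC/C=C(\O[Si](C)(C)C)C(C)=C
F6 | step 4 | racemic 10-methyl-9-oxo-2-(prop-2-en-1-yl)undec-10-enal | C=CCC(C=O)CCCCCCC(=O)C(C)=C
F7 | step 4 | (S)-N-[(1E,2S)-10-methyl-9-oxo-2-(prop-2-en-1-yl)undec-10-en-1-ylidene]-2-methylpropane-2-sulfinamide | C=CC[C@@H](/C=N/[S@@](=O)C(C)(C)C)CCCCCCC(=O)C(C)=C
F8 | step 13 | macrocyclic dialdehyde (3-oxopropyl on C9 and C9′) | O=C1[C@@H](C)CN([S@@](=O)C(C)(C)C)[C@@H]2[C@@H](CCC=O)CCCCC[C@H]3C(=O)[C@@H](C)CN([S@@](=O)C(C)(C)C)[C@@H]3[C@H](CCC=O)CCCCC[C@H]12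
F9 | step 15 | macrocyclic bis(amino alcohol) | O=C1[C@@H](C)CN[C@@H]2[C@@H](CCCO)CCCCC[C@H]3C(=O)[C@@H](C)CN[C@@H]3[C@H](CCCO)CCCCC[C@H]12
A1 | alternative 1 | seco-diene: two complete quinolizidinones joined by chain a, allyl on C1, but-3-enyl on C9′ | C=CC[C@@H]1C(=O)[C@@H](C)CN2CCC[C@H]([C@H]12)CCCCC[C@H]3C(=O)[C@@H](C)CN4CCC[C@H](CCC=C)[C@H]34
A2 | alternative 2 | 24-membered bis(piperidin-2-one) diketone | O=C1N2CCC[C@H]1CCCCCCC(=O)[C@@H](C)CN3CCC[C@@H](C3=O)CCCCCCC(=O)[C@@H](C)C2
A3 | alternative 3 | dimethyl nonanedioate | COC(=O)CCCCCCCC(=O)OC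
A4 | alternative 3 | dimethyl 2,10-dioxocyclohexadecane-1,9-dicarboxylate | COC(=O)C1CCCCCCC(=O)C(C(=O)OC)CCCCCCC1=O
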